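## Analysis of the target

Palstatin (19) is a flavonolignan. It is a 5,7-dihydroxyflavone (rings A and C) whose ring B is fused at C3' and C4' through two oxygens to a 2,3-dihydro-1,4-dioxine ring and carries a methoxy group at C5'. In the dioxane ring, Ca is bonded to O3' and carries the 4-hydroxy-3,5-dimethoxyphenyl (syringyl) ring, and Cb is bonded to O4' and carries CH2OH; both are R, so aryl and hydroxymethyl are trans. These two adjacent centres are the only stereocentres. They lie far from any group that could relay chirality, so they must be set absolutely and relative to each other. Sensitive sites are the Ca–O3' bond (a benzylic aryl ether para to an oxygen substituent, open to ionisation by strong acid and to hydrogenolysis), the three phenols and the primary alcohol that must be told apart, and the chromone enone. The synthesis is hard on three counts: the regiochemistry of the dioxane (Ca on O3', not on O4'), the threo/trans configuration, and the position of C3' meta to the carbonyl-bearing C1', which rules out nucleophilic aromatic substitution by an alkoxide. The strategy rests on that atom: C3' can carry bromine ortho to the C4' oxygen, O4' can be tied to Cb beforehand, and the C3'–O3' bond can then be made by palladium catalysis from the threo alcohol 10 without touching either C–O bond at the stereocentres.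

## Retrosynthetic reasoning

19 ⇒ 18. The last bonds cut are three O–benzyl bonds: the phenols at C5, C7 and on the syringyl ring are carried as benzyl ethers. Benzyl survives every base and the dilute acid used on the way, and one hydrogenolysis removes all three. The final step only has to spare the chromone double bond and the benzylic Ca–O3' bond.

18 ⇒ 16. Ring C is opened at O1–C2, which leads to the ortho-hydroxyaryl 1,3-diketone 16. Its acid cyclodehydration is the most dependable entry to a flavone. A primary silyl ether cannot be expected to survive the protic acid this needs, so its loss is planned into the same operation (through 17) and the primary alcohol of 18 is left free.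

16 ⇒ 15 ⇒ 12 + 14. The C2–C3 bond is cut. Made directly, it would be an intermolecular C-acylation of a ketone enolate; made through aryl ester 15 it becomes an easy O-acylation followed by an intramolecular O-to-C acyl shift. This divides the molecule into the ring A ketone 14 and the ring B acid 12. Ketone 14 comes from 13 by etherification of the two hydroxyls that are not hydrogen-bonded to the carbonyl; acid 12 is the saponified form of ester 11.

11 ⇒ 10. The dioxane is opened at C3'–O3'. Of the four C–O bonds of the ring, this is the only one whose formation leaves both stereocentres untouched and needs no substitution at the benzylic carbon Ca, where a para-oxygenated aryl group invites ionisation. The gain is that ring, regiochemistry and configuration are decided separately: in 10 the oxygen on Ca is a free hydroxyl and C3' carries bromine, so O3' can only join Ca to C3'. The forward reaction has to achieve oxidative addition at an electron-rich aryl bromide and then C–O reductive elimination from a secondary benzylic alkoxide faster than β-hydride elimination. It must use the secondary hydroxyl only, which is why the primary one is silylated.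

10 ⇒ 9 ⇒ 8. The silyl ether is removed and the primary alcohol is traced back to a methyl ester at Cb. The ester serves the preceding step (it makes Cb epimerisable) but must be gone before the base-mediated ring closure, where a β-hydroxy ester would epimerise or undergo retro-aldol cleavage. The forward reduction must distinguish the activated aliphatic ester from the aryl ester on ring B.

8 ⇒ 7. Both stereocentres are removed together by going back to the β-keto ester 7. Cb in 7 lies between two carbonyl groups and epimerises freely, so a reagent-controlled reduction of the ketone can funnel both epimers into one syn hydroxy ester. The forward reaction has to set Ca absolutely and Cb relative to Ca in one dynamic kinetic resolution.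

7 ⇒ 4 + 6. The Cb–O4' bond is cut. Phenol 6 has a single hydroxyl, at C4', flanked by the bromine at C3' and the methoxy group at C5'. Insertion of the carbenoid from diazo ester 4 into this O–H bond fixes the regiochemistry of the future dioxane without any differentiation of two ring B oxygens.

4 ⇒ 3 ⇒ 2 ⇒ 1, and 6 ⇒ 5. The diazo group comes from diazo transfer to β-keto ester 3, the ester carbon from C-acylation of methyl ketone 2, and 2 from benzylation of 1, which already holds the complete syringyl substitution pattern. Phenol 6 is obtained by brominating 5 ortho to its hydroxyl, so the ester oxidation level needed for ring C is present from the start and no aldehyde has to be oxidised beside a free phenol.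

## Alternatives that were turned down

Alternative 1: ring A from an aryne.
- Disconnection: C8a–O1 and C4a–C4 of the flavone, back to the ring B arylpropiolic acid A2 (finished benzodioxane, all hydroxyls benzylated) and the ortho-silylaryl triflate A3.
- Forward key step: a fluoride source releases the 3,5-dialkoxyaryne from A3. The carboxylate oxygen of A2 adds to the aryne carbon remote from the flanking benzyloxy group, the aryl anion formed next to that group attacks the acyl carbon, and the strained four-membered adduct opens to the ortho-hydroxyaryl ynone A1. No ring has closed at that point; a separate 6-endo oxa-Michael addition would give ring C.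
- For it: the inductive polarisation of a 3-alkoxyaryne matches the regiochemistry needed (oxygen at C8a, acyl carbon at C4a). Ring A arrives in one event. No protic acid is used, so the CH2OH can be a benzyl ether and one hydrogenolysis ends the synthesis.
- Against it: the step makes neither a ring nor a stereocentre, so the whole benzodioxane problem remains. A2 needs about four steps of homologation from an ester of the type of 11, and A3 is itself a multistep compound. Arylpropiolic acids decarboxylate readily under basic fluoride conditions, the alkyne can engage the aryne, the phenoxide of A1 can be arylated by a second aryne, and closure of A1 can go 5-exo to an aurone.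
- Comparison: on convergence at the flavone stage and on mildness towards the benzylic aryl ether this alternative is the stronger one. The chosen route pays with a longer, classical sequence to ring C and a planned desilylation, but those steps are dependable, and its one uncertain step is the one that builds the stereodefined heterocycle.

Alternative 2: ring C by carbonylative three-component coupling.
- Disconnection: C4a–C4, C4–C3 and O1–C2 together, back to the iodophenol A5, a one-carbon carbonyl unit and the ring B alkyne A6 that already contains the chiral benzodioxane.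
- Forward key step: zerovalent palladium inserts into the C–I bond of A5, carbonyl insertion gives an acyl palladium species, coupling with the terminal alkyne A6 gives an ynone, and the amine solvent promotes 6-endo addition of the phenol. The protected flavone A4 should form in one flask.
- For it: three bonds and ring C in one step, the highest convergence of the four plans, and only basic conditions, so the silyl ether and the benzylic aryl ether are safe.
- Against it: in A5 the iodine sits between a hydroxyl and a benzyloxy group on a very electron-rich ring, which slows oxidative addition and carbonyl insertion. Direct alkynylation without carbonyl uptake (leading to a 2-arylbenzofuran) and 5-exo closure to an aurone are the known leaks of this reaction. A5 is not easily made as one regioisomer, because the position between the two benzyloxy groups competes on iodination. A6 needs three further steps from 11. The stereocentres are again not addressed.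
- Comparison: this plan is stronger on step economy after the benzodioxane and on functional-group mildness. It places a selectivity-prone multicomponent step at the very end on the most valuable material and still needs a solution for the dioxane. The chosen strategy offers that solution and keeps the late steps routine.

Alternative 3: dioxane closure by phenoxide opening of an epoxide.
- Disconnection: Cb–O4', back to the epoxy ether A8, in which O3' is already on Ca, the C4' hydroxyl is free and Cb is part of a terminal epoxide of opposite configuration.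
- Forward key step: a carbonate base generates the C4' phenoxide, which opens the epoxide at Cb in a 6-exo-tet mode with inversion, closing the dioxane and releasing the primary alcohol of A7.
- For it: no transition metal, no protecting group on CH2OH, a stereospecific step, and a ring closure of a type long used for 2-hydroxymethyl-1,4-benzodioxanes. As a ring-forming event it is probably safer than a palladium etherification.
- Against it: A8 must already contain the Ca–O3' aryl ether in defined configuration. Making that ether means a substitution at a secondary benzylic carbon bearing a para-alkoxyaryl group, exactly where ionisation erodes configuration. It also needs a ring B with O3' free and O4' masked, the reverse of the natural reactivity of a 3,4-dihydroxybenzoate, and an enantio- and diastereodefined aryl epoxy carbinol. Attack at the CH2 terminus (7-endo) is a minor competing path.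
- Comparison: the risk moves from the ring closure into the preparation of the precursor and into protecting-group work on ring B. The chosen strategy sets both centres in one catalytic reduction, never substitutes at Ca, and gets the O3'/O4' assignment from a phenol with a single hydroxyl.

Key step: step 9

Assumption (remark on the chemistry): the transfer hydrogenation of 7 is taken to follow the facial and syn preference known for aryl ketones and α-alkoxy β-keto esters, which calls for the S,S ligand; should the sense be reversed, the R,R ligand is used instead.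

## Route

Step 1
Reactants: 1 acetosyringone
Product: 2 4'-(benzyloxy)-3',5'-dimethoxyacetophenone
Conditions: BnBr, K2CO3, DMF, 60 °C
Reagents that add atoms: benzyl bromide, `BrCc1ccccc1`
Why: Williamson etherification of the only phenol; the benzyl ether shields the syringyl hydroxyl from the rhodium carbenoid and all later bases and leaves with the ring A benzyl ethers at the end.

Step 2
Reactants: 2 4'-(benzyloxy)-3',5'-dimethoxyacetophenone
Product: 3 methyl 3-[4-(benzyloxy)-3,5-dimethoxyphenyl]-3-oxopropanoate
Conditions: NaH, (MeO)2CO, toluene, 110 °C; then AcOH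
Reagents that add atoms: dimethyl carbonate, `COC(=O)OC`
Why: Claisen-type C-acylation of the methyl ketone enolate; irreversible deprotonation of the β-keto ester product by NaH drives the condensation.

Step 3
Reactants: 3 methyl 3-[4-(benzyloxy)-3,5-dimethoxyphenyl]-3-oxopropanoate
Product: 4 methyl 3-[4-(benzyloxy)-3,5-dimethoxyphenyl]-2-diazo-3-oxopropanoate
Conditions: p-ABSA, Et3N, MeCN, 0 °C → rt
Reagents that add atoms: 4-acetamidobenzenesulfonyl azide (p-ABSA), `CC(=O)Nc1ccc(cc1)S(=O)(=O)N=[N+]=[N-]`
Why: Regitz diazo transfer to an active methylene compound; the 1,3-dicarbonyl is acidic enough for Et3N.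

Step 4
Reactants: 5 methyl vanillate
Product: 6 methyl 3-bromo-4-hydroxy-5-methoxybenzoate
Conditions: Br2, AcOH, rt
Reagents that add atoms: bromine, `BrBr`
Why: Electrophilic aromatic bromination directed by the hydroxyl; its para position is occupied by the ester-bearing carbon and one ortho position by methoxy, so only C5, the future C3', is open.

Step 5
Reactants: 4 methyl 3-[4-(benzyloxy)-3,5-dimethoxyphenyl]-2-diazo-3-oxopropanoate; 6 methyl 3-bromo-4-hydroxy-5-methoxybenzoate
Product: 7 methyl 3-[4-(benzyloxy)-3,5-dimethoxyphenyl]-2-[2-bromo-6-methoxy-4-(methoxycarbonyl)phenoxy]-3-oxopropanoate (racemic, labile at C2)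
Conditions: Rh2(OAc)4 (1 mol %), toluene, 80 °C, slow addition of 4
Reagents that add atoms: none
Why: Rhodium carbenoid O–H insertion into a phenol; the single hydroxyl of 6 is the only protic site, so Cb becomes bonded to O4', and slow addition of 4 limits carbene dimerisation; the new centre is formed racemic, which is wanted for step 6.

Step 6
Reactants: 7 methyl 3-[4-(benzyloxy)-3,5-dimethoxyphenyl]-2-[2-bromo-6-methoxy-4-(methoxycarbonyl)phenoxy]-3-oxopropanoate
Product: 8 methyl (2S,3R)-3-[4-(benzyloxy)-3,5-dimethoxyphenyl]-2-[2-bromo-6-methoxy-4-(methoxycarbonyl)phenoxy]-3-hydroxypropanoate (syn)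
Conditions: RuCl(p-cymene)[(S,S)-TsDPEN] (2 mol %), HCO2H/Et3N (5:2), CH2Cl2, 30 °C
Reagents that add atoms: none
Why: Noyori-type asymmetric transfer hydrogenation with dynamic kinetic resolution; Et3N equilibrates the Cb epimers of 7 through the enol faster than hydride transfer, the aryl ketone is reduced on the face fixed by the aryl/p-cymene contact (R at Ca with the S,S ligand), and as with α-alkoxy β-keto esters the syn (threo) isomer is preferred, so both centres are set here.

Step 7
Reactants: 8 methyl (2S,3R)-3-[4-(benzyloxy)-3,5-dimethoxyphenyl]-2-[2-bromo-6-methoxy-4-(methoxycarbonyl)phenoxy]-3-hydroxypropanoate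
Product: 9 methyl 4-{[(1R,2R)-1-[4-(benzyloxy)-3,5-dimethoxyphenyl]-1,3-dihydroxypropan-2-yl]oxy}-3-bromo-5-methoxybenzoate (threo diol)
Conditions: NaBH4, THF/MeOH, 0 °C → rt
Reagents that add atoms: none
Why: Borohydride reduction of an ester activated by its α-aryloxy and β-hydroxy groups, while the conjugated, electron-rich methyl benzoate is far less electrophilic and should remain; no bond at a stereocentre is broken, and the descriptor at Cb changes from S to R only because the CIP ranking of its substituents changes.

Step 8
Reactants: 9 methyl 4-{[(1R,2R)-1-[4-(benzyloxy)-3,5-dimethoxyphenyl]-1,3-dihydroxypropan-2-yl]oxy}-3-bromo-5-methoxybenzoate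
Product: 10 methyl 4-{[(1R,2R)-1-[4-(benzyloxy)-3,5-dimethoxyphenyl]-3-[(tert-butyldimethylsilyl)oxy]-1-hydroxypropan-2-yl]oxy}-3-bromo-5-methoxybenzoate
Conditions: TBSCl, imidazole, CH2Cl2, 0 °C
Reagents that add atoms: tert-butyldimethylsilyl chloride, `CC(C)(C)[Si](C)(C)Cl`
Why: Silylation selective for the primary over the hindered secondary benzylic hydroxyl; this protection is essential because the primary hydroxyl could otherwise close an isomeric six-membered ring onto C3' in step 9.

Step 9
Reactants: 10 methyl 4-{[(1R,2R)-1-[4-(benzyloxy)-3,5-dimethoxyphenyl]-3-[(tert-butyldimethylsilyl)oxy]-1-hydroxypropan-2-yl]oxy}-3-bromo-5-methoxybenzoate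
Product: 11 methyl (2R,3R)-3-[4-(benzyloxy)-3,5-dimethoxyphenyl]-2-{[(tert-butyldimethylsilyl)oxy]methyl}-8-methoxy-2,3-dihydro-1,4-benzodioxine-6-carboxylate (trans)
Conditions: Pd(OAc)2 (5 mol %), rac-2-(di-tert-butylphosphino)-1,1'-binaphthyl (6 mol %), Cs2CO3, toluene, 70 °C
Reagents that add atoms: none
Why: Pd(OAc)2 is reduced in the flask to zerovalent palladium carrying one bulky phosphine, which inserts into the C3'–Br bond of 10. The hydroxyl at Ca then binds the divalent palladium aryl and is deprotonated by Cs2CO3, giving a seven-membered aryl palladium alkoxide chelate. C–O reductive elimination forms C3'–O3' and contracts this palladacycle to the six-membered dioxane; the ring therefore closes by reductive elimination at an aryl carbon (formally a 6-exo ring formation), not by a nucleophilic substitution. The closest known reaction type is the palladium-catalysed intramolecular etherification of ortho-tethered aryl bromides with secondary alcohols, which is established for 1,4-benzodioxanes and runs without loss of configuration at the carbinol carbon. No stereocentre is created: neither the Ca–O nor the Cb–O bond is broken, so the 1R,2R (threo) arrangement of 10 is carried into the trans 2R,3R ring of 11. The selectivity needed is reductive elimination over β-hydride elimination from the benzylic alkoxide, and the crowded, electron-rich di-tert-butylphosphino biaryl ligand secures it by accelerating C–O elimination at a monoligated palladium centre. The choice between the two hydroxyls is secured by the silyl ether on the primary one, and the weak, poorly soluble carbonate spares the methyl ester and the Cb–H, which is no longer acidic once the ester at Cb has been reduced.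

Step 10
Reactants: 11 methyl (2R,3R)-3-[4-(benzyloxy)-3,5-dimethoxyphenyl]-2-{[(tert-butyldimethylsilyl)oxy]methyl}-8-methoxy-2,3-dihydro-1,4-benzodioxine-6-carboxylate
Product: 12 (2R,3R)-3-[4-(benzyloxy)-3,5-dimethoxyphenyl]-2-{[(tert-butyldimethylsilyl)oxy]methyl}-8-methoxy-2,3-dihydro-1,4-benzodioxine-6-carboxylic acid
Conditions: LiOH·H2O, THF/MeOH/H2O, 40 °C; then dilute HCl to pH 4, 0 °C
Reagents that add atoms: lithium hydroxide, `[Li+].[OH-]`
Why: Saponification of the methyl benzoate by acyl substitution; the primary silyl ether and the aryl and benzyl ethers are stable to aqueous LiOH at this temperature, and brief cold acidification spares the silyl ether.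

Step 11
Reactants: 13 2,4,6-trihydroxyacetophenone
Product: 14 4,6-bis(benzyloxy)-2-hydroxyacetophenone
Conditions: BnBr (2.05 equiv), K2CO3, DMF, rt
Reagents that add atoms: benzyl bromide, `BrCc1ccccc1`
Why: Williamson etherification; the para hydroxyl and one ortho hydroxyl react, while the last ortho hydroxyl stays hydrogen-bonded to the ketone and unreactive under these mild conditions.

Step 12
Reactants: 12 (2R,3R)-3-[4-(benzyloxy)-3,5-dimethoxyphenyl]-2-{[(tert-butyldimethylsilyl)oxy]methyl}-8-methoxy-2,3-dihydro-1,4-benzodioxine-6-carboxylic acid; 14 4,6-bis(benzyloxy)-2-hydroxyacetophenone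
Product: 15 2-acetyl-3,5-bis(benzyloxy)phenyl (2R,3R)-3-[4-(benzyloxy)-3,5-dimethoxyphenyl]-2-{[(tert-butyldimethylsilyl)oxy]methyl}-8-methoxy-2,3-dihydro-1,4-benzodioxine-6-carboxylate
Conditions: EDC·HCl, DMAP, CH2Cl2, rt
Reagents that add atoms: none
Why: Steglich esterification; acyl transfer through the acylpyridinium ion overcomes the low nucleophilicity of the hydrogen-bonded phenol, and the neutral conditions leave the silyl ether alone.

Step 13
Reactants: 15 2-acetyl-3,5-bis(benzyloxy)phenyl (2R,3R)-3-[4-(benzyloxy)-3,5-dimethoxyphenyl]-2-{[(tert-butyldimethylsilyl)oxy]methyl}-8-methoxy-2,3-dihydro-1,4-benzodioxine-6-carboxylate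
Product: 16 1-[2,4-bis(benzyloxy)-6-hydroxyphenyl]-3-[(2R,3R)-3-[4-(benzyloxy)-3,5-dimethoxyphenyl]-2-{[(tert-butyldimethylsilyl)oxy]methyl}-8-methoxy-2,3-dihydro-1,4-benzodioxin-6-yl]propane-1,3-dione
Conditions: t-BuOK, THF, 0 °C → rt; then AcOH
Reagents that add atoms: none
Why: Baker–Venkataraman rearrangement; the ketone enolate attacks the neighbouring aryl ester carbonyl through a six-membered transition state and the acyl group moves from O to C, forming C2–C3, with the diketonate/phenoxide as thermodynamic sink.

Step 14
Reactants: 16 1-[2,4-bis(benzyloxy)-6-hydroxyphenyl]-3-[(2R,3R)-3-[4-(benzyloxy)-3,5-dimethoxyphenyl]-2-{[(tert-butyldimethylsilyl)oxy]methyl}-8-methoxy-2,3-dihydro-1,4-benzodioxin-6-yl]propane-1,3-dione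
Product: 18 5,7-bis(benzyloxy)-2-[(2R,3R)-3-[4-(benzyloxy)-3,5-dimethoxyphenyl]-2-(hydroxymethyl)-8-methoxy-2,3-dihydro-1,4-benzodioxin-6-yl]-4H-chromen-4-one, via desilylated diketone 17 (not isolated)
Conditions: TsOH·H2O (cat.), MeOH/THF, rt, then 60 °C
Reagents that add atoms: none
Why: Acid-catalysed methanolysis of the primary silyl ether at room temperature, then on warming the classical flavone cyclodehydration (addition of the phenol to the protonated diketone and loss of water to the 4-pyranone); the benzyl ethers and the benzodioxane, whose para oxygen is still benzylated, should tolerate catalytic sulfonic acid in methanol.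

Step 15
Reactants: 18 5,7-bis(benzyloxy)-2-[(2R,3R)-3-[4-(benzyloxy)-3,5-dimethoxyphenyl]-2-(hydroxymethyl)-8-methoxy-2,3-dihydro-1,4-benzodioxin-6-yl]-4H-chromen-4-one
Product: 19 palstatin, 5,7-dihydroxy-2-[(2R,3R)-3-(4-hydroxy-3,5-dimethoxyphenyl)-2-(hydroxymethyl)-8-methoxy-2,3-dihydro-1,4-benzodioxin-6-yl]-4H-chromen-4-one
Conditions: H2 (1 atm), 10% Pd/C, THF/MeOH, rt
Reagents that add atoms: none
Why: Hydrogenolysis of three aryl benzyl ethers; the chromone double bond and the cyclic benzylic C–O bond of the dioxane are much slower to reduce at atmospheric pressure and room temperature, and the reaction is stopped once the benzyl ethers are consumed.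

## Compound list

```
1 | acetosyringone (4'-hydroxy-3',5'-dimethoxyacetophenone) | CC(=O)c1cc(OC)c(O)c(OC)c1 | starting material
2 | 4'-(benzyloxy)-3',5'-dimethoxyacetophenone | CC(=O)c1cc(OC)c(OCc2ccccc2)c(OC)c1 | intermediate
3 | methyl 3-[4-(benzyloxy)-3,5-dimethoxyphenyl]-3-oxopropanoate | COC(=O)CC(=O)c1cc(OC)c(OCc2ccccc2)c(OC)c1 | intermediate
4 | methyl 3-[4-(benzyloxy)-3,5-dimethoxyphenyl]-2-diazo-3-oxopropanoate | COC(=O)C(=[N+]=[N-])C(=O)c1cc(OC)c(OCc2ccccc2)c(OC)c1 | intermediate
5 | methyl vanillate (methyl 4-hydroxy-3-methoxybenzoate) | COC(=O)c1ccc(O)c(OC)c1 | starting material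
6 | methyl 3-bromo-4-hydroxy-5-methoxybenzoate | COC(=O)c1cc(Br)c(O)c(OC)c1 | intermediate
7 | methyl 3-[4-(benzyloxy)-3,5-dimethoxyphenyl]-2-[2-bromo-6-methoxy-4-(methoxycarbonyl)phenoxy]-3-oxopropanoate (racemic) | COC(=O)C(Oc1c(Br)cc(C(=O)OC)cc1OC)C(=O)c1cc(OC)c(OCc2ccccc2)c(OC)c1 | intermediate
8 | methyl (2S,3R)-3-[4-(benzyloxy)-3,5-dimethoxyphenyl]-2-[2-bromo-6-methoxy-4-(methoxycarbonyl)phenoxy]-3-hydroxypropanoate (syn) | COc1cc([C@@H](O)[C@H](Oc2c(Br)cc(C(=O)OC)cc2OC)C(=O)OC)cc(OC)c1OCc1ccccc1 | intermediate
9 | methyl 4-{[(1R,2R)-1-[4-(benzyloxy)-3,5-dimethoxyphenyl]-1,3-dihydroxypropan-2-yl]oxy}-3-bromo-5-methoxybenzoate (threo diol) | COc1cc([C@@H](O)[C@H](Oc2c(Br)cc(C(=O)OC)cc2OC)CO)cc(OC)c1OCc1ccccc1 | intermediate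
10 | methyl 4-{[(1R,2R)-1-[4-(benzyloxy)-3,5-dimethoxyphenyl]-3-[(tert-butyldimethylsilyl)oxy]-1-hydroxypropan-2-yl]oxy}-3-bromo-5-methoxybenzoate (threo bromo alcohol) | COc1cc([C@@H](O)[C@H](Oc2c(Br)cc(C(=O)OC)cc2OC)CO[Si](C)(C)C(C)(C)C)cc(OC)c1OCc1ccccc1 | intermediate
11 | methyl (2R,3R)-3-[4-(benzyloxy)-3,5-dimethoxyphenyl]-2-{[(tert-butyldimethylsilyl)oxy]methyl}-8-methoxy-2,3-dihydro-1,4-benzodioxine-6-carboxylate (trans) | COc1cc([C@H]2Oc3cc(C(=O)OC)cc(OC)c3O[C@@H]2CO[Si](C)(C)C(C)(C)C)cc(OC)c1OCc1ccccc1 | intermediate
12 | (2R,3R)-3-[4-(benzyloxy)-3,5-dimethoxyphenyl]-2-{[(tert-butyldimethylsilyl)oxy]methyl}-8-methoxy-2,3-dihydro-1,4-benzodioxine-6-carboxylic acid | COc1cc([C@H]2Oc3cc(C(=O)O)cc(OC)c3O[C@@H]2CO[Si](C)(C)C(C)(C)C)cc(OC)c1OCc1ccccc1 | intermediate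
13 | 2,4,6-trihydroxyacetophenone | CC(=O)c1c(O)cc(O)cc1O | starting material
14 | 4,6-bis(benzyloxy)-2-hydroxyacetophenone | CC(=O)c1c(O)cc(OCc2ccccc2)cc1OCc1ccccc1 | intermediate
15 | 2-acetyl-3,5-bis(benzyloxy)phenyl ester of acid 12 | COc1cc([C@H]2Oc3cc(C(=O)Oc4cc(OCc5ccccc5)cc(OCc5ccccc5)c4C(C)=O)cc(OC)c3O[C@@H]2CO[Si](C)(C)C(C)(C)C)cc(OC)c1OCc1ccccc1 | intermediate
16 | 1-[2,4-bis(benzyloxy)-6-hydroxyphenyl]-3-[(2R,3R)-3-[4-(benzyloxy)-3,5-dimethoxyphenyl]-2-{[(tert-butyldimethylsilyl)oxy]methyl}-8-methoxy-2,3-dihydro-1,4-benzodioxin-6-yl]propane-1,3-dione | COc1cc([C@H]2Oc3cc(C(=O)CC(=O)c4c(O)cc(OCc5ccccc5)cc4OCc6ccccc6)cc(OC)c3O[C@@H]2CO[Si](C)(C)C(C)(C)C)cc(OC)c1OCc1ccccc1 | intermediate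
17 | desilylated diketone, 1-[2,4-bis(benzyloxy)-6-hydroxyphenyl]-3-[(2R,3R)-3-[4-(benzyloxy)-3,5-dimethoxyphenyl]-2-(hydroxymethyl)-8-methoxy-2,3-dihydro-1,4-benzodioxin-6-yl]propane-1,3-dione | COc1cc([C@H]2Oc3cc(C(=O)CC(=O)c4c(O)cc(OCc5ccccc5)cc4OCc6ccccc6)cc(OC)c3O[C@@H]2CO)cc(OC)c1OCc1ccccc1 | intermediate (not isolated)
18 | 5,7-bis(benzyloxy)-2-[(2R,3R)-3-[4-(benzyloxy)-3,5-dimethoxyphenyl]-2-(hydroxymethyl)-8-methoxy-2,3-dihydro-1,4-benzodioxin-6-yl]-4H-chromen-4-one (tri-O-benzyl palstatin) | COc1cc([C@H]2Oc3cc(-c4cc(=O)c5c(OCc6ccccc6)cc(OCc6ccccc6)cc5o4)cc(OC)c3O[C@@H]2CO)cc(OC)c1OCc1ccccc1 | intermediate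
19 | palstatin | COc1cc([C@H]2Oc3cc(-c4cc(=O)c5c(O)cc(O)cc5o4)cc(OC)c3O[C@@H]2CO)cc(OC)c1O | target
```

## Step count and least certain steps

Total step count: 15. Longest linear sequence: 13 steps (from 1 to 19 through steps 1–3, 5–10 and 12–15); steps 4 and 11 prepare 6 and 14 on side branches.

Step 9 (key step).
- Most likely failure: β-hydride elimination from the palladium-bound benzylic alkoxide outruns C–O reductive elimination, which destroys the carbinol centre and leads to hydrodebromination. A second path is base-induced migration of the silyl group from the primary to the secondary oxygen, followed by ring closure through the primary oxygen.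
- Fallback, setting out from 10 and returning at 11: the same ring is closed from the other end of the C3'–O3'–Ca unit. Miyaura borylation of 10 (bis(pinacolato)diboron, Pd(dppf)Cl2, KOAc, dioxane, 90 °C) should give the pinacol boronate F1. Oxidation (NaBO3·4H2O, THF/H2O, rt) should give the C3' phenol F2. Catalytic camphorsulfonic acid (CH2Cl2, 4 Å sieves, 0 °C → rt) then ionises the para-benzyloxybenzylic alcohol and O3' traps the cation. Cb is not touched, and the trans ring with both substituents equatorial is the thermodynamic product, so 11 is reached with Ca under thermodynamic control.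

Step 6.
- Most likely failure: poor syn/anti or facial selectivity, because the bulky, weakly coordinating 2,6-disubstituted aryloxy group may not steer the reduction the way a simple alkoxy group does. Hydride transfer to the electron-rich aryl ketone may also be slow.
- Fallback, setting out from 6 and returning at 9 (steps 5 to 7 are bypassed): an auxiliary-controlled aldol reaction sets both centres. Phenol 6 is O-alkylated with commercial (S)-4-benzyl-3-(chloroacetyl)oxazolidin-2-one F3 (K2CO3, NaI cat., MeCN, rt) to the aryloxyacetyl imide F4. Evans syn-aldol reaction of its Z boron enolate (Bu2BOTf, i-Pr2NEt, CH2Cl2, −78 → 0 °C) with commercial 4-(benzyloxy)-3,5-dimethoxybenzaldehyde F5 should give the 2S,3R syn adduct F6 through a closed chair transition state. NaBH4 in THF/H2O then cleaves the imide reductively to diol 9 and returns the auxiliary.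

Step 5.
- Most likely failure: slow O–H insertion into a hindered, weakly nucleophilic 2,6-disubstituted phenol, so that carbene dimerisation, Wolff rearrangement or insertion into traces of water takes over.
- Fallback, setting out from 3 and returning at 7 (step 3 is bypassed): the Cb–O4' bond is made by substitution. β-Keto ester 3 is chlorinated at C2 (SO2Cl2, CH2Cl2, 0 °C) to the α-chloro β-keto ester F7, which is displaced by the phenoxide of 6 (K2CO3, acetone, 50 °C) to give 7.

Step 15.
- Most likely failure: over-reduction, either hydrogenolysis of the benzylic Ca–O3' bond once the para oxygen of the syringyl ring is free, or saturation of C2–C3 of the chromone.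
- Fallback, setting out from 18 and ending at 19: the benzyl ethers are cleaved by a Lewis acid instead of by reduction (BCl3, pentamethylbenzene as cation scavenger, CH2Cl2, −78 °C). No new intermediate is made.

## Further compounds

```
F1 | step 9 | methyl 4-{[(1R,2R)-1-[4-(benzyloxy)-3,5-dimethoxyphenyl]-3-[(tert-butyldimethylsilyl)oxy]-1-hydroxypropan-2-yl]oxy}-3-methoxy-5-(4,4,5,5-tetramethyl-1,3,2-dioxaborolan-2-yl)benzoate | COc1cc([C@@H](O)[C@H](Oc2c(B3OC(C)(C)C(C)(C)O3)cc(C(=O)OC)cc2OC)CO[Si](C)(C)C(C)(C)C)cc(OC)c1OCc1ccccc1
F2 | step 9 | methyl 4-{[(1R,2R)-1-[4-(benzyloxy)-3,5-dimethoxyphenyl]-3-[(tert-butyldimethylsilyl)oxy]-1-hydroxypropan-2-yl]oxy}-3-hydroxy-5-methoxybenzoate | COc1cc([C@@H](O)[C@H](Oc2c(O)cc(C(=O)OC)cc2OC)CO[Si](C)(C)C(C)(C)C)cc(OC)c1OCc1ccccc1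
F3 | step 6 | (S)-4-benzyl-3-(chloroacetyl)oxazolidin-2-one | O=C(CCl)N1[C@@H](Cc2ccccc2)COC1=O
F4 | step 6 | methyl 4-{2-[(S)-4-benzyl-2-oxooxazolidin-3-yl]-2-oxoethoxy}-3-bromo-5-methoxybenzoate | COC(=O)c1cc(Br)c(OCC(=O)N2[C@@H](Cc3ccccc3)COC2=O)c(OC)c1
F5 | step 6 | 4-(benzyloxy)-3,5-dimethoxybenzaldehyde | COc1cc(C=O)cc(OC)c1OCc1ccccc1
F6 | step 6 | methyl 4-{[(2S,3R)-3-[4-(benzyloxy)-3,5-dimethoxyphenyl]-1-[(S)-4-benzyl-2-oxooxazolidin-3-yl]-3-hydroxy-1-oxopropan-2-yl]oxy}-3-bromo-5-methoxybenzoate (syn aldol adduct) | COc1cc([C@@H](O)[C@H](Oc2c(Br)cc(C(=O)OC)cc2OC)C(=O)N2[C@@H](Cc3ccccc3)COC2=O)cc(OC)c1OCc1ccccc1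
F7 | step 5 | methyl 3-[4-(benzyloxy)-3,5-dimethoxyphenyl]-2-chloro-3-oxopropanoate | COC(=O)C(Cl)C(=O)c1cc(OC)c(OCc2ccccc2)c(OC)c1
F0 | step 15 | none | none
A1 | alternative 1 | ortho-hydroxyaryl ynone, 1-[2,4-bis(benzyloxy)-6-hydroxyphenyl]-3-[(2R,3R)-3-[4-(benzyloxy)-3,5-dimethoxyphenyl]-2-[(benzyloxy)methyl]-8-methoxy-2,3-dihydro-1,4-benzodioxin-6-yl]prop-2-yn-1-one | COc1cc([C@H]2Oc3cc(C#CC(=O)c4c(O)cc(OCc5ccccc5)cc4OCc4ccccc4)cc(OC)c3O[C@@H]2COCc4ccccc4)cc(OC)c1OCc1ccccc1
A2 | alternative 1 | 3-[(2R,3R)-3-[4-(benzyloxy)-3,5-dimethoxyphenyl]-2-[(benzyloxy)methyl]-8-methoxy-2,3-dihydro-1,4-benzodioxin-6-yl]propiolic acid | COc1cc([C@H]2Oc3cc(C#CC(=O)O)cc(OC)c3O[C@@H]2COCc4ccccc4)cc(OC)c1OCc1ccccc1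
A3 | alternative 1 | 3,5-bis(benzyloxy)-2-(trimethylsilyl)phenyl trifluoromethanesulfonate | C[Si](C)(C)c1c(OS(=O)(=O)C(F)(F)F)cc(OCc2ccccc2)cc1OCc1ccccc1
A4 | alternative 2 | tri-O-benzyl O-TBS palstatin | COc1cc([C@H]2Oc3cc(-c4cc(=O)c5c(OCc6ccccc6)cc(OCc6ccccc6)cc5o4)cc(OC)c3O[C@@H]2CO[Si](C)(C)C(C)(C)C)cc(OC)c1OCc1ccccc1
A5 | alternative 2 | 3,5-bis(benzyloxy)-2-iodophenol | Oc1cc(OCc2ccccc2)cc(OCc2ccccc2)c1I
A6 | alternative 2 | (2R,3R)-3-[4-(benzyloxy)-3,5-dimethoxyphenyl]-2-{[(tert-butyldimethylsilyl)oxy]methyl}-6-ethynyl-8-methoxy-2,3-dihydro-1,4-benzodioxine | COc1cc([C@H]2Oc3cc(C#C)cc(OC)c3O[C@@H]2CO[Si](C)(C)C(C)(C)C)cc(OC)c1OCc1ccccc1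
A7 | alternative 3 | methyl (2R,3R)-3-[4-(benzyloxy)-3,5-dimethoxyphenyl]-2-(hydroxymethyl)-8-methoxy-2,3-dihydro-1,4-benzodioxine-6-carboxylate | COc1cc([C@H]2Oc3cc(C(=O)OC)cc(OC)c3O[C@@H]2CO)cc(OC)c1OCc1ccccc1
A8 | alternative 3 | methyl 3-{(R)-[4-(benzyloxy)-3,5-dimethoxyphenyl][(2S)-oxiran-2-yl]methoxy}-4-hydroxy-5-methoxybenzoate | COc1cc([C@@H](Oc2cc(C(=O)OC)cc(OC)c2O)[C@@H]3CO3)cc(OC)c1OCc1ccccc1
```
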